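**Assumption:** the SMILES is read as 7S; 1'R,6'R (trans) in the cyclohexenyl group; 2''R,3''R,4''S (2'',3''-anti, 3'',4''-syn) in the acyl chain.

**Retrosynthetic overview**
1. Target ⇒ cleave the C7–O ester bond: a 7-hydroxy azaphilone plus silyl-protected (2R,3R,4S)-3-hydroxy-2,4-dimethylhexanoic acid; the acid ⇒ anti boron aldol of benzyl propanoate with (S)-2-methylbutanal, from (S)-2-methylbutan-1-ol.
2. 7-Hydroxy azaphilone ⇒ key step: the C7–O bond is made by a [2,3]-sigmatropic oxygen shift in the aryl λ5-iodanyl ether formed from IBX and a 6,8-dihydroxy-2-benzopyrylium (as its anhydrobase).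
3. Benzopyrylium ⇒ orthoformate (C1) plus an arylacetyl-cyclohexenone β-diketone ⇒ Claisen C-acylation of the α'-enolate of (R)-5-methylcyclohex-2-enone (from (R)-pulegone) by a (3,5-dihydroxy-4-methylphenyl)acetyl chloride (Arndt–Eistert from 3,5-dihydroxy-4-methylbenzoic acid).
4. Ring order: the cyclohexenone ring (pulegone) and the benzene ring are bought; the pyran ring is closed third; the carbocycle is dearomatised last to the 6,8-dione.
5. Stereocenters: C4'' and C6' are bought; C2''/C3'' come from the aldol under control of C4''; C1' settles by equilibration next to C6'; C7 forms without facial control (about 1:1) and is resolved as diastereomeric esters.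

**Route**

Step 1
Reactants: 1 (S)-2-methylbutan-1-ol
Product: 2 (S)-2-methylbutanal
Conditions: TEMPO (1 mol %), KBr (10 mol %), NaOCl (1.1 equiv), NaHCO3, CH2Cl2/H2O, 0 °C; dried CH2Cl2 solution used directly
Reagents that add atoms: none
Why: Anelli (oxoammonium/hypochlorite) oxidation stops at the aldehyde and, being fast at 0 °C under bicarbonate buffering, leaves the α-stereocenter unracemised.

Step 2
Reactants: 2 (S)-2-methylbutanal; 3 benzyl propanoate
Product: 5 benzyl (2R,3R,4S)-3-hydroxy-2,4-dimethylhexanoate, via boron enolate 4 (not isolated)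
Conditions: 3, (c-C6H11)2BOTf (1.5 equiv), Et3N (1.8 equiv), CH2Cl2, −78 °C, 2 h; then 2 (1.3 equiv), −78 → 0 °C; pH 7 buffer, MeOH, 30% H2O2; chromatography
Reagents that add atoms: none
Why: Anti-selective boron aldol of an ester (Abiko–Masamune conditions): enolate 4, with methyl trans to O–B, reacts through a Zimmerman–Traxler chair to set C2/C3 anti, and Felkin–Anh addition to the α-methyl aldehyde sets C3 syn to the purchased C4 center, so (2R,3R,4S)-5 is the major isomer (facial selectivity for Me versus Et is only moderate, roughly 3–4:1, and the minor isomers are removed by chromatography).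

Step 3
Reactants: 5 benzyl (2R,3R,4S)-3-hydroxy-2,4-dimethylhexanoate
Product: 6 benzyl (2R,3R,4S)-2,4-dimethyl-3-(triethylsilyloxy)hexanoate
Conditions: Et3SiOTf (1.3 equiv), 2,6-lutidine (2 equiv), CH2Cl2, −78 → 0 °C
Reagents that add atoms: triethylsilyl triflate, CC[Si](CC)(CC)OS(=O)(=O)C(F)(F)F
Why: Silyl triflate O-silylation of a hindered secondary alcohol with a non-nucleophilic base touches no stereocenter.

Step 4
Reactants: 6 benzyl (2R,3R,4S)-2,4-dimethyl-3-(triethylsilyloxy)hexanoate
Product: 7 (2R,3R,4S)-2,4-dimethyl-3-(triethylsilyloxy)hexanoic acid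
Conditions: H2 (1 atm), 10% Pd/C, EtOAc, rt
Reagents that add atoms: none
Why: Hydrogenolysis of the benzyl ester in a non-protic solvent leaves the triethylsilyl ether and all three stereocenters intact.

Step 5
Reactants: 8 (R)-(+)-pulegone
Product: 9 pulegone oxide [(6R)-2,2,6-trimethyl-1-oxaspiro[2.5]octan-4-one; both spiro epimers]
Conditions: 30% H2O2, LiOH (cat.), MeOH, 0 °C → rt
Reagents that add atoms: hydrogen peroxide, OO
Why: Weitz–Scheffer nucleophilic epoxidation of the enone; the new spiro center is destroyed in step 6 and the remote methyl center is untouched.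

Step 6
Reactants: 9 pulegone oxide
Product: 10 (5R)-5-methyl-2-(phenylsulfanyl)cyclohexan-1-one (both C2 epimers)
Conditions: PhSNa (1.2 equiv), THF, reflux; aqueous work-up
Reagents that add atoms: sodium benzenethiolate, [Na+].[S-]c1ccccc1
Why: Thiolate opening of the α,β-epoxy ketone at the α-carbon followed by retro-aldol loss of acetone gives the α-sulfanyl ketone; C5 is untouched and the C2 epimers converge in step 7.

Step 7
Reactants: 10 (5R)-5-methyl-2-(phenylsulfanyl)cyclohexan-1-one
Product: 12 (R)-5-methylcyclohex-2-en-1-one, via sulfoxide 11 (not isolated)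
Conditions: mCPBA (1.0 equiv), CH2Cl2, −78 °C; then CaCO3, toluene, 80 °C
Reagents that add atoms: none
Why: Sulfide oxidation and thermal syn-elimination of benzenesulfenic acid (sulfoxide pyrolysis) can only run toward C3, giving the 2-ene with the 5R center preserved.

Step 8
Reactants: 13 3,5-dihydroxy-4-methylbenzoic acid
Product: 15 3,5-bis(tert-butyldimethylsilyloxy)-4-methylbenzoic acid, via silyl ester 14 (not isolated)
Conditions: t-BuMe2SiCl (3.5 equiv), imidazole (7 equiv), DMF, rt; then AcOH/THF/H2O (3:1:1), rt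
Reagents that add atoms: tert-butyldimethylsilyl chloride, CC(C)(C)[Si](C)(C)Cl
Why: Exhaustive silylation followed by selective solvolysis of the much more labile silyl ester leaves two aryl silyl ethers that tolerate the acid chloride, diazoketone and enolate chemistry that follows.

Step 9
Reactants: 15 3,5-bis(tert-butyldimethylsilyloxy)-4-methylbenzoic acid
Product: 17 1-[3,5-bis(tert-butyldimethylsilyloxy)-4-methylphenyl]-2-diazoethan-1-one, via acid chloride 16 (not isolated)
Conditions: (COCl)2 (1.5 equiv), DMF (cat.), CH2Cl2, 0 °C → rt, evaporate; CH2N2 (3 equiv), Et2O, 0 °C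
Reagents that add atoms: diazomethane, C=[N+]=[N-]
Why: First half of the Arndt–Eistert homologation: the acyl chloride acylates diazomethane and a second equivalent scavenges HCl.

Step 10
Reactants: 17 1-[3,5-bis(tert-butyldimethylsilyloxy)-4-methylphenyl]-2-diazoethan-1-one
Product: 19 2-[3,5-bis(tert-butyldimethylsilyloxy)-4-methylphenyl]acetic acid, via aryl ketene 18 (not isolated)
Conditions: AgO2CPh (10 mol %), Et3N (3 equiv), THF/H2O (9:1), rt, dark
Reagents that add atoms: water, O
Why: Silver-promoted Wolff rearrangement gives the aryl ketene, which adds water to give the homologous arylacetic acid.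

Step 11
Reactants: 19 2-[3,5-bis(tert-butyldimethylsilyloxy)-4-methylphenyl]acetic acid; 12 (R)-5-methylcyclohex-2-en-1-one
Product: 23 (5R,6R)-6-[2-(3,5-dihydroxy-4-methylphenyl)acetyl]-5-methylcyclohex-2-en-1-one, via acid chloride 20 (not isolated), via lithium dienolate 21 (not isolated), via bis-silyl diketone 22 (not isolated)
Conditions: 19, Me2C=C(Cl)NMe2 (1.1 equiv), CH2Cl2, 0 °C → rt, evaporate; 12 (2.2 equiv), LiN(i-Pr)2 (2.2 equiv), toluene/THF, −78 °C; add 20, −78 °C, 1 h; AcOH, then Bu4NF, THF, 0 °C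
Reagents that add atoms: none
Why: Claisen-type C-acylation: kinetic α'-deprotonation of the enone gives cross-conjugated dienolate 21, which is acylated at C6 by 20 (a second equivalent of enolate takes up the acidic diketone proton), and buffered fluoride then frees the phenols; the new C6 center is enolisable and is fixed only later, under thermodynamic control by the adjacent 5R-methyl center.

Step 12
Reactants: 23 (5R,6R)-6-[2-(3,5-dihydroxy-4-methylphenyl)acetyl]-5-methylcyclohex-2-en-1-one
Product: 25 8-hydroxy-7-methyl-3-[(1R,6R)-6-methyl-2-oxocyclohex-3-en-1-yl]-6H-isochromen-6-one, via keto-aldehyde 24 (not isolated)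
Conditions: HC(OEt)3 (3 equiv), CF3CO2H/CH2Cl2 (1:4), 0 °C → rt; evaporate; aq. NaHCO3
Reagents that add atoms: triethyl orthoformate, CCOC(OCC)OCC
Why: Orthoformate C-formylation of the resorcinol ring ortho to the side chain (the two candidate positions are equivalent and doubly activated) gives 24, whose side-chain ketone oxygen closes on the aldehyde with loss of water to form the pyran ring as a 2-benzopyrylium (isolated as anhydrobase 25), while the acidic C1' center equilibrates to the trans (1R,6R) arrangement beside the pulegone-derived methyl.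

Step 13
Reactants: 25 8-hydroxy-7-methyl-3-[(1R,6R)-6-methyl-2-oxocyclohex-3-en-1-yl]-6H-isochromen-6-one
Product: 28 (7S)-7-hydroxy-7-methyl-3-[(1R,6R)-6-methyl-2-oxocyclohex-3-en-1-yl]-6H-isochromene-6,8(7H)-dione, via aryloxy-λ5-iodane 26 (not isolated), via 7-O-iodane 27 (not isolated)
Conditions: IBX (1.3 equiv), Bu4NI (5 mol %), ClCH2CH2Cl/CF3CO2H (10:1), rt, 1–2 h
Reagents that add atoms: 2-iodoxybenzoic acid (IBX), O=C1OI(=O)(O)c2ccccc12
Why: Hydroxylative phenol dearomatisation: the phenolic oxygen binds pentavalent iodine to give 26, and the I=O oxygen is delivered to the ortho carbon C7 through a five-membered array, a [2,3]-sigmatropic shift that reduces iodine to the trivalent state (27) before hydrolysis gives the tertiary alcohol and the azaphilone chromophore; the planar bicycle offers no facial bias, so 28 forms with its 7R epimer in about 1:1 ratio and the pair is carried on and resolved in step 14.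

Step 14
Reactants: 28 (7S)-7-hydroxy-7-methyl-3-[(1R,6R)-6-methyl-2-oxocyclohex-3-en-1-yl]-6H-isochromene-6,8(7H)-dione (as the C7-epimer mixture from step 13); 7 (2R,3R,4S)-2,4-dimethyl-3-(triethylsilyloxy)hexanoic acid
Product: 30 (7S)-7-methyl-3-[(1R,6R)-6-methyl-2-oxocyclohex-3-en-1-yl]-6,8-dioxo-7,8-dihydro-6H-isochromen-7-yl (2R,3R,4S)-2,4-dimethyl-3-(triethylsilyloxy)hexanoate, via acid chloride 29 (not isolated)
Conditions: 7 (2.5 equiv), Me2C=C(Cl)NMe2, CH2Cl2, 0 °C → rt; then 28, DMAP (3 equiv), CH2Cl2, 0 °C → rt; chromatographic removal of the 7R ester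
Reagents that add atoms: none
Why: DMAP-mediated acyl transfer from acid chloride 29 (made under neutral conditions so the α-center is not epimerised through a ketene) to the tertiary C7 alcohol; the three acid stereocenters turn the C7 epimers into separable diastereomeric esters, and the 7S ester is collected.

Step 15
Reactants: 30 (7S)-7-methyl-3-[(1R,6R)-6-methyl-2-oxocyclohex-3-en-1-yl]-6,8-dioxo-7,8-dihydro-6H-isochromen-7-yl (2R,3R,4S)-2,4-dimethyl-3-(triethylsilyloxy)hexanoate
Product: 31 Muyocopronone A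
Conditions: HF·pyridine, THF, 0 °C → rt
Reagents that add atoms: none
Why: Fluoride cleavage of the triethylsilyl ether under mildly acidic conditions free of N–H nucleophiles, which the azaphilone, ester and enone tolerate; the enolisable C1' center stays in its thermodynamic trans arrangement and no other stereocenter is affected.

**Compound list**
1 | (S)-2-methylbutan-1-ol | CC[C@H](C)CO | starting material
2 | (S)-2-methylbutanal | CC[C@H](C)C=O | intermediate
3 | benzyl propanoate | CCC(=O)OCc1ccccc1 | starting material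
4 | dicyclohexylboron enolate of benzyl propanoate, C-methyl trans to the O–B oxygen | C/C=C(/OB(C1CCCCC1)C1CCCCC1)OCc1ccccc1 | intermediate
5 | benzyl (2R,3R,4S)-3-hydroxy-2,4-dimethylhexanoate | CC[C@H](C)[C@@H](O)[C@@H](C)C(=O)OCc1ccccc1 | intermediate
6 | benzyl (2R,3R,4S)-2,4-dimethyl-3-(triethylsilyloxy)hexanoate | CC[C@H](C)[C@@H](O[Si](CC)(CC)CC)[C@@H](C)C(=O)OCc1ccccc1 | intermediate
7 | (2R,3R,4S)-2,4-dimethyl-3-(triethylsilyloxy)hexanoic acid | CC[C@H](C)[C@@H](O[Si](CC)(CC)CC)[C@@H](C)C(=O)O | intermediate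
8 | (R)-(+)-pulegone, (5R)-5-methyl-2-(propan-2-ylidene)cyclohexan-1-one | C[C@@H]1CCC(=C(C)C)C(=O)C1 | starting material
9 | pulegone oxide, (6R)-2,2,6-trimethyl-1-oxaspiro[2.5]octan-4-one (both spiro epimers) | C[C@@H]1CCC2(OC2(C)C)C(=O)C1 | intermediate
10 | (5R)-5-methyl-2-(phenylsulfanyl)cyclohexan-1-one (both C2 epimers) | C[C@@H]1CCC(Sc2ccccc2)C(=O)C1 | intermediate
11 | (5R)-5-methyl-2-(phenylsulfinyl)cyclohexan-1-one | C[C@@H]1CCC(S(=O)c2ccccc2)C(=O)C1 | intermediate
12 | (R)-5-methylcyclohex-2-en-1-one | C[C@@H]1CC=CC(=O)C1 | intermediate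
13 | 3,5-dihydroxy-4-methylbenzoic acid | Cc1c(O)cc(cc1O)C(=O)O | starting material
14 | tert-butyldimethylsilyl 3,5-bis(tert-butyldimethylsilyloxy)-4-methylbenzoate | Cc1c(O[Si](C)(C)C(C)(C)C)cc(cc1O[Si](C)(C)C(C)(C)C)C(=O)O[Si](C)(C)C(C)(C)C | intermediate
15 | 3,5-bis(tert-butyldimethylsilyloxy)-4-methylbenzoic acid | Cc1c(O[Si](C)(C)C(C)(C)C)cc(cc1O[Si](C)(C)C(C)(C)C)C(=O)O | intermediate
16 | 3,5-bis(tert-butyldimethylsilyloxy)-4-methylbenzoyl chloride | Cc1c(O[Si](C)(C)C(C)(C)C)cc(cc1O[Si](C)(C)C(C)(C)C)C(=O)Cl | intermediate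
17 | 1-[3,5-bis(tert-butyldimethylsilyloxy)-4-methylphenyl]-2-diazoethan-1-one | Cc1c(O[Si](C)(C)C(C)(C)C)cc(cc1O[Si](C)(C)C(C)(C)C)C(=O)C=[N+]=[N-] | intermediate
18 | [3,5-bis(tert-butyldimethylsilyloxy)-4-methylphenyl]ketene | Cc1c(O[Si](C)(C)C(C)(C)C)cc(C=C=O)cc1O[Si](C)(C)C(C)(C)C | intermediate
19 | 2-[3,5-bis(tert-butyldimethylsilyloxy)-4-methylphenyl]acetic acid | Cc1c(O[Si](C)(C)C(C)(C)C)cc(CC(=O)O)cc1O[Si](C)(C)C(C)(C)C | intermediate
20 | 2-[3,5-bis(tert-butyldimethylsilyloxy)-4-methylphenyl]acetyl chloride | Cc1c(O[Si](C)(C)C(C)(C)C)cc(CC(=O)Cl)cc1O[Si](C)(C)C(C)(C)C | intermediate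
21 | lithium (6R)-6-methylcyclohexa-1,3-dien-2-olate (kinetic α'-enolate of 12) | C[C@@H]1CC=CC([O-])=C1.[Li+] | intermediate
22 | (5R,6R)-6-{2-[3,5-bis(tert-butyldimethylsilyloxy)-4-methylphenyl]acetyl}-5-methylcyclohex-2-en-1-one (largely enolised) | Cc1c(O[Si](C)(C)C(C)(C)C)cc(CC(=O)[C@@H]2C(=O)C=CC[C@H]2C)cc1O[Si](C)(C)C(C)(C)C | intermediate
23 | (5R,6R)-6-[2-(3,5-dihydroxy-4-methylphenyl)acetyl]-5-methylcyclohex-2-en-1-one (largely enolised) | Cc1c(O)cc(CC(=O)[C@@H]2C(=O)C=CC[C@H]2C)cc1O | intermediate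
24 | 2,4-dihydroxy-3-methyl-6-{2-[(1R,6R)-6-methyl-2-oxocyclohex-3-en-1-yl]-2-oxoethyl}benzaldehyde | Cc1c(O)cc(CC(=O)[C@@H]2C(=O)C=CC[C@H]2C)c(C=O)c1O | intermediate
25 | 8-hydroxy-7-methyl-3-[(1R,6R)-6-methyl-2-oxocyclohex-3-en-1-yl]-6H-isochromen-6-one (anhydrobase of the 6,8-dihydroxy-2-benzopyrylium) | CC1=C(O)C2=COC([C@@H]3C(=O)C=CC[C@H]3C)=CC2=CC1=O | intermediate
26 | 8-O-(1-oxo-3-oxo-1λ5,2-benziodoxol-1-yl) ether of 25 | CC1=C(OI4(=O)OC(=O)c5ccccc45)C2=COC([C@@H]3C(=O)C=CC[C@H]3C)=CC2=CC1=O | intermediate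
27 | (7S)-7-methyl-7-[(3-oxo-1λ3,2-benziodoxol-1-yl)oxy]-3-[(1R,6R)-6-methyl-2-oxocyclohex-3-en-1-yl]-6H-isochromene-6,8(7H)-dione | O=C1OI(O[C@@]2(C)C(=O)C=C3C=C([C@@H]4C(=O)C=CC[C@H]4C)OC=C3C2=O)c2ccccc12 | intermediate
28 | (7S)-7-hydroxy-7-methyl-3-[(1R,6R)-6-methyl-2-oxocyclohex-3-en-1-yl]-6H-isochromene-6,8(7H)-dione (obtained with its 7R epimer) | O[C@@]1(C)C(=O)C=C2C=C([C@@H]3C(=O)C=CC[C@H]3C)OC=C2C1=O | intermediate
29 | (2R,3R,4S)-2,4-dimethyl-3-(triethylsilyloxy)hexanoyl chloride | CC[C@H](C)[C@@H](O[Si](CC)(CC)CC)[C@@H](C)C(=O)Cl | intermediate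
30 | (7S)-7-methyl-3-[(1R,6R)-6-methyl-2-oxocyclohex-3-en-1-yl]-6,8-dioxo-7,8-dihydro-6H-isochromen-7-yl (2R,3R,4S)-2,4-dimethyl-3-(triethylsilyloxy)hexanoate | CC[C@H](C)[C@@H](O[Si](CC)(CC)CC)[C@@H](C)C(=O)O[C@@]1(C)C(=O)C=C2C=C([C@@H]3C(=O)C=CC[C@H]3C)OC=C2C1=O | intermediate
31 | Muyocopronone A, (7S)-7-methyl-3-[(1R,6R)-6-methyl-2-oxocyclohex-3-en-1-yl]-6,8-dioxo-7,8-dihydro-6H-isochromen-7-yl (2R,3R,4S)-3-hydroxy-2,4-dimethylhexanoate | CC[C@H](C)[C@@H](O)[C@@H](C)C(=O)O[C@@]1(C)C(=O)C=C2C=C([C@@H]3C(=O)C=CC[C@H]3C)OC=C2C1=O | target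

**Step count and risks**

Total step count: 15. Longest linear sequence: 8 steps (13 → 31 through steps 8–15; equally 8 → 31 through steps 5–7 and 11–15).

Step 11 (C-acylation of dienolate 21 by the enolisable chloride 20) may give O-acylation or ketene-derived by-products. The fallback sets out from 19 and comes back at 23. Reduce 19 with BH3·THF to 2-[3,5-bis(tert-butyldimethylsilyloxy)-4-methylphenyl]ethan-1-ol F1, and oxidise it with Dess–Martin periodinane to 2-[3,5-bis(tert-butyldimethylsilyloxy)-4-methylphenyl]acetaldehyde F2. Add F2 to dienolate 21 (from 12 and LiN(i-Pr)2, THF, −78 °C; aldol addition, which outruns proton transfer) to give (5R,6R)-6-{2-[3,5-bis(tert-butyldimethylsilyloxy)-4-methylphenyl]-1-hydroxyethyl}-5-methylcyclohex-2-en-1-one F3 as carbinol epimers. Oxidise F3 with Dess–Martin periodinane to diketone 22 and desilylate with Bu4NF/AcOH to 23.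

Step 12 (one-pot orthoformate cascade on a free β-diketone and enone) may O-alkylate the diketone or attack the benzylic carbon. The fallback sets out from 23 and comes back at 25. Formylation and ring closure are separated: Rieche formylation (Cl2CHOMe, TiCl4, CH2Cl2, −78 → 0 °C, then aq. HCl) holds the diketone as its titanium chelate while the titanium phenoxide directs the electrophile ortho, and keto-aldehyde 24 is isolated. Cyclodehydration of 24 in CF3CO2H/CH2Cl2 followed by aq. NaHCO3 then gives 25. This fallback makes no compound outside the list (F0).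

Step 14 (esterification of the hindered tertiary C7 alcohol with a hindered α-branched acid chloride) may be slow or erode C2''. The fallback sets out from 25 and 7 and comes back at 30, bypassing steps 13 and 14. Heat PhI(OAc)2 with 7 (2 equiv) in chlorobenzene under reduced pressure, distilling off acetic acid, to give phenyl-λ3-iodanediyl bis[(2R,3R,4S)-2,4-dimethyl-3-(triethylsilyloxy)hexanoate] F4. Treat 25 with F4 in CH2Cl2/CF3CH2OH at −20 °C (Wessely-type oxidative acyloxylation: the phenol exchanges onto trivalent iodine, the carboxylate attacks C7 and iodobenzene leaves). This gives 30 and its 7R epimer directly, and they are separated by chromatography.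

Further compounds
F1 | step 11 | 2-[3,5-bis(tert-butyldimethylsilyloxy)-4-methylphenyl]ethan-1-ol | Cc1c(O[Si](C)(C)C(C)(C)C)cc(CCO)cc1O[Si](C)(C)C(C)(C)C
F2 | step 11 | 2-[3,5-bis(tert-butyldimethylsilyloxy)-4-methylphenyl]acetaldehyde | Cc1c(O[Si](C)(C)C(C)(C)C)cc(CC=O)cc1O[Si](C)(C)C(C)(C)C
F3 | step 11 | (5R,6R)-6-{2-[3,5-bis(tert-butyldimethylsilyloxy)-4-methylphenyl]-1-hydroxyethyl}-5-methylcyclohex-2-en-1-one (carbinol epimers) | Cc1c(O[Si](C)(C)C(C)(C)C)cc(CC(O)[C@@H]2C(=O)C=CC[C@H]2C)cc1O[Si](C)(C)C(C)(C)C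
F0 | step 12 | none | none
F4 | step 14 | phenyl-λ3-iodanediyl bis[(2R,3R,4S)-2,4-dimethyl-3-(triethylsilyloxy)hexanoate] | CC[C@H](C)[C@@H](O[Si](CC)(CC)CC)[C@@H](C)C(=O)OI(OC(=O)[C@H](C)[C@H](O[Si](CC)(CC)CC)[C@@H](C)CC)c1ccccc1
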